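In a one-step world, electrophile + nucleophile gives target, and each electrophile lost takes one nucleophile. With 1.50 equiv charged, the electrophile is the limiting reagent and [nucleophile] ends near 0.5 equiv. I count turnovers: one turnover is a fall of [electrophile] by a factor e.

| setting | delta | epsilon | north | north-east | south |
|---|---|---|---|---|---|
| electrophile | 0.054 M | 0.054 M | 0.054 M | 0.054 M | 0.054 M |
| nucleophile | 1.5 equiv | 1.5 equiv | 1.50 equiv | 1.50 equiv | 1.50 equiv |
| free base | 1.5 equiv | 3.9 equiv | 1.80 equiv | 1.20 equiv | 2.70 equiv |
| remark | run made earlier | run made earlier |  |  |  |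
| time |  |  | 8.0 d | 8.0 d | 8.0 d |

| run | time / d | electrophile / % | target / % |
|---|---|---|---|
| delta | 0.833 | 51.2 | 46.6 |
| delta | 1.67 | 29.7 | 64.1 |
| delta | 2.50 | 18.2 | 74.1 |
| delta | 3.00 | 14.5 | 77.3 |
| delta | 4.00 | 9.3 | 81.5 |
| delta | 5.00 | 6.2 | 84.9 |
| delta | 6.00 | 3.9 | 85.6 |
| epsilon | 0.333 | 75.1 | 24.7 |
| epsilon | 0.833 | 51.1 | 47.1 |
| epsilon | 1.67 | 30.3 | 64.8 |
| epsilon | 2.50 | 18.5 | 74.4 |
| epsilon | 3.00 | 14.1 | 77.7 |
| epsilon | 4.00 | 9.3 | 82.2 |
| epsilon | 6.00 | 3.8 | 85.0 |

(readings scatter by 0.5 percentage points)

- part of the electrophile that has reacted at the end, north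
- part of the electrophile that has reacted at the end, north-east
- part of the electrophile that has reacted at the end, south
- what raising the equivalents of free base from its lowest to its highest value here does to the part of the electrophile that has reacted (changes below 5 percentage points count as none) (no change / it falls / it rises)



1. At 4.00 d, delta and epsilon both hold 9.3% electrophile, although free base differs, 1.5 equiv against 3.9 equiv. So I use one reckoning for all three flasks, though north-east lies below both runs.
2. Crude lower bound: if nothing reacts after delta's last reading, 96.1% has reacted. The crude upper bound is 100%.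
3. Upper bound: delta's last stretch runs at 0.435 d⁻¹. In the one-step world the rate falls as [nucleophile] falls, so holding it up to 8.0 d gives 98.4%.
4. Lower bound: that stretch had about 0.566 equiv of nucleophile, which gives the turnover constant, turnovers per day per equivalent of nucleophile (pseudo-first-order rate = constant × [nucleophile]), 0.768 d⁻¹. At 0.5 equiv the rate is 0.384 d⁻¹, which gives 98.2%.
5. Both rates are read from delta's last reading, so I move that reading by its scatter and reckon each rate again, with the reading at 4.00 d held. Taken as 4.40%, it lowers the lower bound to 97.7%. Taken as 3.40%, it raises the upper bound to 98.8%. That is my bracket.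

The forecast says 98.1% for north, 97.8% for north-east and 98.1% for south, with no change, since “the rate does not depend on base in that range”. All three values stand inside my bracket, north-east close to its lower end.

The flasks give 98.4%, 98.3% and 98.4%, with no change (0.11 percentage points).

    electrophile + nucleophile → acid set free + target (k = 0.00830 M⁻¹ min⁻¹)
    nucleophile + acid set free ⇌ protonated nucleophile, settled at all times (K = 120 M⁻¹)
    acid set free + free base ⇌ salt of the base, settled at all times (K = 7800 M⁻¹)
    crystals ⇌ acid set free, rate k4*(cs4 - [acid set free]) while solid is left; crystals form when [acid set free] > cs4 (solubility = 3.10 mM, k = 0.0480 min⁻¹)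
    target → over-reaction product (k = 3.90 × 10⁻⁷ min⁻¹)
    electrophile + target → side product (k = 9.30 × 10⁻⁴ M⁻¹ min⁻¹)

Summing the constant over the whole run, with [nucleophile] falling as electrophile reacts, gives 98.4% for north at 8.0 d, where the flask gives 98.4%. The same sum for north read at 50 h gives 78.6%. That flask gives 76.0%, with 70.0% target and 5.93% side product.

The runs are simulated with constants of no real substance, noise included.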